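**Plan**
- Retrosynthesis (flavone numbering throughout): the sulfonic acid is masked as its neopentyl ester. Ring A is then cut at C5–C6 and C6–C7, which removes C6 with its sulfur as the α-carbanion of neopentyl methanesulfonate and leaves a 6-aryl-4-pyranone whose ring ester and acetate arm are the future C5 and C7.
- The pyranone (ring C, with ring B attached) is cut at O1–C2 and C4–C4a into dimethyl 3-oxoglutarate and 3-(4-methoxyphenyl)propioloyl chloride.
- Forward: ring B is bought; ring C is closed first (C-acylation, then oxa-Michael closure); ring A is closed last by a Claisen–Dieckmann [5+1] annulation; the neopentyl ester is cleaved at the end.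
- Feature that permits the key step: C6 is the single carbon between the oxygen-bearing carbons C5 and C7 and carries the sulfur, so it can enter as a sulfonyl-stabilised CH2 that is acylated twice by two ester carbons held cis on the C4a=C8a bond of the pyranone.
- Stereochemistry: the target has no stereocentre, so none has to be set.

Key step: step 4

Assumption: the target is taken as the free sulfonic acid as drawn, so the last step ends with acidification.

**Step 1**
Reactants: 1 3-(4-methoxyphenyl)prop-2-ynoic acid
Product: 2 3-(4-methoxyphenyl)prop-2-ynoyl chloride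
Conditions: (COCl)2, DMF (cat.), CH2Cl2, 0 °C to rt; concentrated and used crude
Reagents that add atoms: oxalyl chloride, O=C(Cl)C(=O)Cl
Why: Acid chloride formation through the chloroiminium species from oxalyl chloride and catalytic DMF runs under neutral conditions at or below room temperature, which arylpropiolic acids tolerate.

**Step 2**
Reactants: 2 3-(4-methoxyphenyl)prop-2-ynoyl chloride; 3 dimethyl 3-oxopentanedioate
Product: 5 methyl 2-(2-methoxy-2-oxoethyl)-6-(4-methoxyphenyl)-4-oxo-4H-pyran-3-carboxylate, via triketone ynone 4 (not isolated)
Conditions: MgCl2, pyridine, CH2Cl2, 0 °C to rt; 1 M HCl work-up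
Reagents that add atoms: none
Why: Soft enolisation of the β-keto ester as its magnesium chelate directs a Claisen-type C-acylation, and the enol oxygen of triketone 4 then adds 6-endo-dig to the ynone (oxa-Michael addition), the classical way from arylpropioloyl chlorides and β-keto esters to 6-aryl-4-pyranone-3-carboxylates.

**Step 3**
Reactants: 6 2,2-dimethylpropan-1-ol; 7 methanesulfonyl chloride
Product: 8 neopentyl methanesulfonate
Conditions: Et3N, CH2Cl2, 0 °C
Reagents that add atoms: none
Why: Mesylation through the sulfene generated from MsCl and Et3N takes place at oxygen, so the hindered neopentyl carbon does not slow it.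

**Step 4**
Reactants: 5 methyl 2-(2-methoxy-2-oxoethyl)-6-(4-methoxyphenyl)-4-oxo-4H-pyran-3-carboxylate; 8 neopentyl methanesulfonate
Product: 11 neopentyl 5,7-dihydroxy-2-(4-methoxyphenyl)-4-oxo-4H-chromene-6-sulfonate, via lithiated neopentyl methanesulfonate 9 (not isolated), via β-keto sulfonate 10 (not isolated)
Conditions: 8 (3.2 equiv), n-BuLi (3.0 equiv), THF, −78 °C; then 5 pre-treated with LiN(SiMe3)2 (1.0 equiv, THF, −78 °C), DMPU, −78 to 0 °C; then MeOH, 0 °C to rt; 1 M HCl
Reagents that add atoms: none
Why: Proposed new method: LiN(SiMe3)2 first turns the acidic C8 methylene of 5 into its extended enolate, which protects the pyranone against conjugate addition and leaves the ring-bound C5 ester (sharing the charge with the C4 and C7 carbonyls, hence attenuated but still acylating) as the site where carbanion 9 undergoes Claisen acylation to β-keto sulfonate 10; methanol then allows proton exchange, so that the doubly stabilised C6 carbanion attacks the C7 ester once C8 is reprotonated and the resulting 1,3-dione enolises to the aromatic 5,7-diol. The closest known reaction types are the Claisen acylation of α-lithiated alkyl methanesulfonates by esters to β-keto sulfonates, the acylation of sulfur-stabilised carbanions by salicylate-type esters that carry an ortho oxido group, and the Dieckmann-type aromatising closures of 3-oxoglutarate and homophthalate diesters; their union as a [5+1] annulation on a pyranone diester is new. Ring A closes in a 6-exo-trig mode, the two reacting carbonyls being held cis on the C4a=C8a double bond. No stereocentre is formed. The step needs attack at an ester carbonyl instead of addition to C2 or C4 of the pyranone, which the enolate charge and the 2-aryl group should secure, and C- instead of O-acylation in the closure, which the reversible alkoxide medium and the aromatic driving force should secure. Since O1 never leaves C8a and C6 ends up bonded to both C5 and C7 whichever ester reacts first, the sulfonate can only arrive at C6.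

**Step 5**
Reactants: 11 neopentyl 5,7-dihydroxy-2-(4-methoxyphenyl)-4-oxo-4H-chromene-6-sulfonate
Product: 12 niruriflavone, 5,7-dihydroxy-2-(4-methoxyphenyl)-4-oxo-4H-chromene-6-sulfonic acid
Conditions: Me4NCl, DMF, 160 °C; then 1 M HCl, C18 reverse-phase desalting
Reagents that add atoms: none
Why: SN2 dealkylation at the neopentyl carbon by chloride in a hot dipolar aprotic solvent is the established cleavage of neopentyl sulfonates, the sulfonate being a far better leaving group than the aryloxide of the 4'-methyl ether, and protonation then gives the free sulfonic acid.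

**Compound list**
1 | 3-(4-methoxyphenyl)prop-2-ynoic acid | COc1ccc(cc1)C#CC(=O)O | starting material
2 | 3-(4-methoxyphenyl)prop-2-ynoyl chloride | COc1ccc(cc1)C#CC(=O)Cl | intermediate
3 | dimethyl 3-oxopentanedioate | COC(=O)CC(=O)CC(=O)OC | starting material
4 | dimethyl 2-[3-(4-methoxyphenyl)prop-2-ynoyl]-3-oxopentanedioate (triketone ynone, formed in the flask) | COC(=O)CC(=O)C(C(=O)OC)C(=O)C#Cc1ccc(OC)cc1 | intermediate
5 | methyl 2-(2-methoxy-2-oxoethyl)-6-(4-methoxyphenyl)-4-oxo-4H-pyran-3-carboxylate | COC(=O)Cc1oc(cc(=O)c1C(=O)OC)-c1ccc(OC)cc1 | intermediate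
6 | 2,2-dimethylpropan-1-ol | CC(C)(C)CO | starting material
7 | methanesulfonyl chloride | CS(=O)(=O)Cl | starting material
8 | neopentyl methanesulfonate (2,2-dimethylpropyl methanesulfonate) | CS(=O)(=O)OCC(C)(C)C | intermediate
9 | lithiated neopentyl methanesulfonate, [(2,2-dimethylpropoxy)sulfonyl]methyllithium (formed in the flask) | [Li]CS(=O)(=O)OCC(C)(C)C | intermediate
10 | methyl 2-[3-{2-[(2,2-dimethylpropoxy)sulfonyl]acetyl}-6-(4-methoxyphenyl)-4-oxo-4H-pyran-2-yl]acetate (β-keto sulfonate, formed in the flask) | COC(=O)Cc1oc(cc(=O)c1C(=O)CS(=O)(=O)OCC(C)(C)C)-c1ccc(OC)cc1 | intermediate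
11 | neopentyl 5,7-dihydroxy-2-(4-methoxyphenyl)-4-oxo-4H-chromene-6-sulfonate | COc1ccc(cc1)-c1cc(=O)c2c(O)c(S(=O)(=O)OCC(C)(C)C)c(O)cc2o1 | intermediate
12 | niruriflavone, 5,7-dihydroxy-2-(4-methoxyphenyl)-4-oxo-4H-chromene-6-sulfonic acid | COc1ccc(-c2cc(=O)c3c(O)c(S(=O)(=O)O)c(O)cc3o2)cc1 | target

**Step count**
Total: 5 steps. Longest linear sequence: 4 steps (1 → 2 → 5 → 11 → 12); step 3 is a one-step side branch.

**Steps most likely to fail**

Step 4 (key step, proposed new method). The carbanion may fail to acylate the charge-attenuated ester before it decomposes on warming, or it may add to the pyranone and open it. The fallback gives up the annulation and uses known chemistry only; it sets out from acid chloride 2 and rejoins the route at target 12, so that steps 2 to 5 are not needed. Friedel–Crafts C-acylation of phloroglucinol by 2 (AlCl3, 1,2-dichloroethane), with 6-endo oxa-Michael closure of the resulting o-hydroxyaryl ynone, should give acacetin F1. K2CO3 and benzyl bromide in acetone should alkylate the more acidic, non-chelated 7-OH to give 7-O-benzylacacetin F2. Benzyltrimethylammonium dichloroiodate with CaCO3 in CH2Cl2–MeOH should iodinate C6, the site flanked by the chelated 5-OH and the 7-ether, to give 7-O-benzyl-6-iodoacacetin F3. Palladium-catalysed sulfination (Pd(OAc)2, P(t-Bu)3·HBF4, DABCO·(SO2)2, Et3N, i-PrOH, 75 °C) should give 7-O-benzylacacetin-6-sulfinic acid F4, which aqueous H2O2 should oxidise to 7-O-benzylacacetin-6-sulfonic acid F5. Hydrogenolysis (H2, Pd/C, MeOH) should then free the 7-OH and give 12.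

Step 2. O-acylation, double acylation or conjugate addition of pyridine to the ynoyl chloride may compete with C-acylation, and the ring closure may stay incomplete. The fallback sets out from 3 and returns to 5. C-acylation of 3 with commercial (E)-3-(4-methoxyphenyl)acryloyl chloride (MgCl2, pyridine, CH2Cl2) should give dimethyl 2-(4-methoxycinnamoyl)-3-oxopentanedioate F6, which has no ynone for pyridine to attack. Oxidative cyclisation with catalytic I2 in DMSO at 110 °C (oxa-Michael closure to the 2,3-dihydropyranone and dehydrogenation, as in the chalcone-to-flavone conversion) should then give 5.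

Step 5. At 160 °C chloride may also demethylate the 4'-ether, or the electron-rich ring may lose the sulfonate by protodesulfonation. The fallback changes the protecting group; it sets out from 5 and returns to 12. The annulation of step 4, run with commercial isobutyl methanesulfonate in place of 8, should give isobutyl 5,7-dihydroxy-2-(4-methoxyphenyl)-4-oxo-4H-chromene-6-sulfonate F7. NaI in refluxing acetone should dealkylate F7 at its β-branched primary carbon, at a temperature at which an aryl methyl ether is inert, and acidification as in step 5 should give 12.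

**Further compounds**
F1 | step 4 | acacetin, 5,7-dihydroxy-2-(4-methoxyphenyl)-4H-chromen-4-one | COc1ccc(cc1)-c1cc(=O)c2c(O)cc(O)cc2o1
F2 | step 4 | 7-(benzyloxy)-5-hydroxy-2-(4-methoxyphenyl)-4H-chromen-4-one | COc1ccc(cc1)-c1cc(=O)c2c(O)cc(OCc3ccccc3)cc2o1
F3 | step 4 | 7-(benzyloxy)-5-hydroxy-6-iodo-2-(4-methoxyphenyl)-4H-chromen-4-one | COc1ccc(cc1)-c1cc(=O)c2c(O)c(I)c(OCc3ccccc3)cc2o1
F4 | step 4 | 7-(benzyloxy)-5-hydroxy-2-(4-methoxyphenyl)-4-oxo-4H-chromene-6-sulfinic acid | COc1ccc(cc1)-c1cc(=O)c2c(O)c(S(=O)O)c(OCc3ccccc3)cc2o1
F5 | step 4 | 7-(benzyloxy)-5-hydroxy-2-(4-methoxyphenyl)-4-oxo-4H-chromene-6-sulfonic acid | COc1ccc(cc1)-c1cc(=O)c2c(O)c(S(=O)(=O)O)c(OCc3ccccc3)cc2o1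
F6 | step 2 | dimethyl 2-[(E)-3-(4-methoxyphenyl)prop-2-enoyl]-3-oxopentanedioate | COC(=O)CC(=O)C(C(=O)OC)C(=O)/C=C/c1ccc(OC)cc1
F7 | step 5 | 2-methylpropyl 5,7-dihydroxy-2-(4-methoxyphenyl)-4-oxo-4H-chromene-6-sulfonate | COc1ccc(cc1)-c1cc(=O)c2c(O)c(S(=O)(=O)OCC(C)C)c(O)cc2o1
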